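## The problem

Target 21 is a dibenzylbutane lignan. Two identical 4-hydroxy-3,5-dimethoxyphenyl rings are joined only through the open chain C7–C8–C8'–C7', and C8 and C8' each carry a methyl group (C9, C9'). No ring other than the two arenes has to be built, so the task reduces to the central C8–C8' bond and the relative configuration across it. The descriptors are (8R,8'S) with identical substituent sets, which is the achiral meso isomer, so absolute control is not needed. The chain is flexible and carries no ring or resident stereocentre that could relay selectivity, so the two centres must be set together in the bond-forming event. The wrong relationship gives the racemic diastereomer, which differs only in the orientation of two methyl groups and would be hard to remove. The fragile groups are the two 2,6-dimethoxyphenols, which are easily oxidised (periodate, metal oxidants, air under base) and would quench enolates and hydrides; the four benzylic CH2 groups also limit the use of strong oxidants. The enabling feature is that C8 and C8' are each a CH bearing one arylmethyl group and one one-carbon group. If C9 is read as a reduced carboxyl carbon and C9' as the remnant of a vinyl group, C8 and C8' become C2 and C3 of a 2,3-bis(arylmethyl)pent-4-enoic acid, the retron of a [3,3] shift of an allyl ester enolate.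

## Retrosynthesis

**21 to 20 (phenol protection).** The two O–H bonds are traced to benzyl ethers in 20. Benzyl is preferred to silyl (at risk with amide base and LiBHEt3) and to acetal groups (an acidic release next to electron-rich arenes) because it tolerates every reagent planned. The free phenols would not tolerate periodate or the enolate chemistry. The forward reaction is a hydrogenolysis on a molecule with nothing else reducible.

**20 to 19 to 18 (both methyl groups at once).** The two C9–H and C9'–H bonds are traced to C–O bonds: bis-mesylate 19 and meso diol 18. Handling both arms together is shorter than deoxygenating one arm at a time, and the symmetry of 18 makes it a convenient checkpoint for diastereomeric purity. The forward reaction is hydride displacement at two primary carbons, which cannot touch the stereocentres.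

**18 to 16 to 15 (differentiating the arms).** One hydroxymethyl is traced to the carboxyl group of acid 15 (via alcohol 16). The other is traced to a vinyl group that loses its terminal carbon by oxidative cleavage and reduction (via lactol 17). Reducing the acid before the cleavage is preferred to the reverse order because the hydroxyl then traps the new aldehyde as a lactol and limits enolisation next to the stereocentre. The cleavage must spare the arenes, which the benzyl ethers ensure.

**15 to 11 (the C8–C8' bond).** The C2–C3 bond of 15 is cut to give allylic ester 11, through lithium enolate 12, silyl ketene acetal 13 and silyl ester 14. Intermolecular ways of making this bond (oxidative enolate dimerisation, alkylation with a secondary electrophile) have no lever on the relative configuration. Cutting C7–C8 instead would require the meso core to be available beforehand. The ester tether turns the bond formation into a concerted, chair-organised event. The precursor has no stereocentre and is made of two halves of nearly equal size. The forward reaction needs one enolate geometry and a pure E alkene.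

**11 to 10 + 6 (the tether).** The ester C–O bond is cut to acid 10 and allylic alcohol 6. This is the only sensible cut, and it leaves two phenylpropanoid-derived pieces. The esterification must be neutral so that the alkene neither migrates nor isomerises.

**6 to 5 to 3 + 4, and 3 to 1 + 2 (the E alkene).** The alcohol is traced to enoate 5, and the C2=C3 bond of 5 is cut by cross-metathesis to allylarene 3 and methyl acrylate 4. The benzyl ether of 3 is cut to 4-allyl-2,6-dimethoxyphenol 1 and benzyl bromide 2. Metathesis with an allylic-oxygenated partner would reach the alcohol oxidation level directly. It would, however, give a thermodynamic E/Z mixture, and every Z molecule would end up in the wrong diastereomer series. The acrylate route costs one reduction and should give the E isomer almost exclusively.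

**10 to 8 to 7 (the acid half).** The benzyl ether of 10 is cut to phenol acid 8 (via benzyl ester 9), and 8 is traced to sinapic acid 7 by addition of H2 across the C=C bond. Hydrogenation must come first, because a benzyl ether would be lost under the same conditions.

## Roads not taken

**Alternative 1: photodimer and ring cleavage.**
- Cut: C8–C8' together with a temporary C7–C7' bond.
- Forward key step: (E)-2-(benzyloxy)-1,3-dimethoxy-5-(prop-1-en-1-yl)benzene A1 (one isomerisation from 3) is irradiated at high concentration. An excimer collapses to the syn head-to-head dimer A2, r-1,c-2-bis[4-(benzyloxy)-3,5-dimethoxyphenyl]-t-3,t-4-dimethylcyclobutane. Its cis methyl groups encode the meso relationship. Reductive cleavage of the doubly benzylic C7–C7' bond and debenzylation would finish.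
- Merits: by far the shortest route, fully symmetric, and the stereochemistry derives from a single alkene geometry.
- Weak points: excited electron-rich propenylarenes mainly undergo E/Z isomerisation. The syn head-to-head dimer needed is the most congested isomer and competes with anti and head-to-tail dimers. The better-behaved radical-cation dimerisation gives the all-trans cyclobutane, which leads to the racemic diastereomer. The ring cleavage needs dissolving-metal conditions.
- Comparison: this road is clearly better in step count. The chosen plan sets against that a stereo-defining step whose outcome follows from two controllable geometries, not from a photochemical product distribution.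

**Alternative 2: furan template.**
- Cut: no C–C bond at the key step; four C–H bonds are formed.
- Forward key step: the planar 2,5-bis[4-(benzyloxy)-3,5-dimethoxyphenyl]-3,4-dimethylfuran A3 takes up two H2 from one face over Pd/C, with loss of the benzyl groups. This gives all-cis-2,5-bis(4-hydroxy-3,5-dimethoxyphenyl)-3,4-dimethyltetrahydrofuran A4. Hydrogenolysis of its two benzylic C–O bonds would then give 21.
- Merits: short and symmetric. A3 comes from carbonyl chemistry in which no stereochemistry matters. Cis addition to a flat ring is a simple stereochemical argument.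
- Weak points: a tetrasubstituted, aryl-conjugated furan is slow to saturate. Benzylic C–O hydrogenolysis can open the ring at the dihydrofuran stage, giving enol or ketone intermediates that lose the cis relationship at C8/C8'. Forcing conditions endanger the arenes.
- Comparison: this road is shorter, and equally good if the hydrogenation proves clean. The chosen plan offers a homogeneous, concerted stereo-defining step with no competing pathway that scrambles C8 or C8'.

**Alternative 3: two-directional Negishi arylation.**
- Cut: both aryl–C7 bonds.
- Forward key step: meso-1,4-diiodo-2,3-dimethylbutane A5 is converted into meso-1,4-bis(iodozincio)-2,3-dimethylbutane A6. This couples at both ends with 2-(benzyloxy)-5-bromo-1,3-dimethoxybenzene A7 under zerovalent palladium catalysis. The product is meso-1,4-bis[4-(benzyloxy)-3,5-dimethoxyphenyl]-2,3-dimethylbutane A8, identical with 20.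
- Merits: the shortest route to 20. The stereocentres are never at risk, because the metal sits one carbon away from them.
- Weak points: the meso core must be bought or separated from its racemic isomer at the start. Two consecutive sp3–sp2 couplings of a β-branched alkylzinc with an electron-rich aryl bromide must both succeed. β-Hydride elimination or protodemetalation at either end gives mono-arylated by-products.
- Comparison: this road is better in step count and in stereochemical security. The chosen plan builds the meso relationship from inexpensive phenylpropanoid feedstocks and does not rely on a stereochemically pure C6 building block or on a twofold coupling.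

Key step: step 7

Remark on the chemistry: because the two aryl groups are identical, the (8R,8'S) target is the meso compound. Racemic intermediates of the correct relative configuration are therefore sufficient, and descriptors marked with an asterisk are relative.

## Route

Step 1
Reactants: 1 4-allyl-2,6-dimethoxyphenol; 2 benzyl bromide
Product: 3 5-allyl-2-(benzyloxy)-1,3-dimethoxybenzene
Conditions: K2CO3, DMF, 60 °C
Reagents that add atoms: none
Why: Williamson etherification; the phenoxide flanked by two methoxy groups is hindered, but benzyl bromide is an unhindered SN2 partner, and carbonate is too weak a base to move the allyl double bond into conjugation.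

Step 2
Reactants: 3 5-allyl-2-(benzyloxy)-1,3-dimethoxybenzene; 4 methyl acrylate
Product: 5 methyl (2E)-4-[4-(benzyloxy)-3,5-dimethoxyphenyl]but-2-enoate
Conditions: 4 (4 equiv), second-generation Grubbs catalyst RuCl2(=CHPh)(PCy3)(H2IMes) (3 mol %), CH2Cl2, 40 °C
Reagents that add atoms: none
Why: Olefin cross-metathesis of a terminal allylarene with an electron-poor acrylate, a pairing in which the acrylate does not homodimerise and ethene loss drives the reaction. The conjugated product should form almost entirely as the E isomer, which is why the alkene geometry is set at the enoate stage.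

Step 3
Reactants: 5 methyl (2E)-4-[4-(benzyloxy)-3,5-dimethoxyphenyl]but-2-enoate
Product: 6 (2E)-4-[4-(benzyloxy)-3,5-dimethoxyphenyl]but-2-en-1-ol
Conditions: iBu2AlH (2.2 equiv), CH2Cl2, −78 °C; aq. potassium sodium tartrate
Reagents that add atoms: none
Why: 1,2-Reduction of an α,β-unsaturated ester with diisobutylaluminium hydride; at low temperature hydride adds only to the carbonyl, and the non-basic reagent leaves the E double bond where it is.

Step 4
Reactants: 7 sinapic acid
Product: 8 3-(4-hydroxy-3,5-dimethoxyphenyl)propanoic acid
Conditions: H2 (1 atm), 10% Pd/C, MeOH, rt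
Reagents that add atoms: none
Why: Heterogeneous hydrogenation of a cinnamic acid double bond; the arene, methoxy and phenol groups are inert. It is done before benzylation because a benzyl ether would not survive.

Step 5
Reactants: 8 3-(4-hydroxy-3,5-dimethoxyphenyl)propanoic acid; 2 benzyl bromide
Product: 10 3-[4-(benzyloxy)-3,5-dimethoxyphenyl]propanoic acid, via benzyl ester 9 (not isolated)
Conditions: 2 (2.3 equiv), K2CO3, DMF, 60 °C; then 2 M NaOH, MeOH, 60 °C; HCl to pH 2
Reagents that add atoms: sodium hydroxide [Na+].[OH-] (its oxygen becomes the carboxyl OH of 10)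
Why: Twofold O-alkylation (phenoxide and carboxylate) followed by saponification in the same flask. Hydroxide cleaves only the benzyl ester by acyl–oxygen cleavage, the aryl benzyl ether is base-stable, and acid–base extraction removes benzyl alcohol.

Step 6
Reactants: 10 3-[4-(benzyloxy)-3,5-dimethoxyphenyl]propanoic acid; 6 (2E)-4-[4-(benzyloxy)-3,5-dimethoxyphenyl]but-2-en-1-ol
Product: 11 (2E)-4-[4-(benzyloxy)-3,5-dimethoxyphenyl]but-2-en-1-yl 3-[4-(benzyloxy)-3,5-dimethoxyphenyl]propanoate
Conditions: EDC·HCl, DMAP (0.2 equiv), CH2Cl2, 0 °C → rt
Reagents that add atoms: none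
Why: Steglich esterification (carbodiimide activation, DMAP acyl transfer) of an unhindered acid with a primary allylic alcohol; the near-neutral conditions leave the position and E geometry of the alkene untouched.

Step 7
Reactants: 11 (2E)-4-[4-(benzyloxy)-3,5-dimethoxyphenyl]but-2-en-1-yl 3-[4-(benzyloxy)-3,5-dimethoxyphenyl]propanoate
Product: 15 (2R*,3R*)-2,3-bis[4-(benzyloxy)-3,5-dimethoxybenzyl]pent-4-enoic acid (anti, racemic), via lithium ester enolate 12 (not isolated), via trimethylsilyl ketene acetal 13 (not isolated), via trimethylsilyl ester 14 (not isolated)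
Conditions: LiN(iPr)2 (1.2 equiv), THF, −78 °C; Me3SiCl, Et3N, −78 °C → rt, then 60 °C; 1 M HCl
Reagents that add atoms: lithium diisopropylamide CC(C)N([Li])C(C)C (its lithium is carried by 12 only); chlorotrimethylsilane C[Si](C)(C)Cl (its Me3Si group is carried by 13 and 14 only); no reagent atom other than hydrogen remains in 15
Why: Ireland–Claisen (ester enolate Claisen) rearrangement; the closest known case is the rearrangement of E-allylic alkanoates through kinetically formed silyl ketene acetals. LiN(iPr)2 in THF removes an α-proton of 11 through a closed, lithium-bridged transition state that keeps the arylmethyl group away from the isopropyl groups; this gives the E(O) enolate 12 (arylmethyl cis to the allyloxy oxygen), and O-silylation fixes that geometry in 13. On warming, 13 undergoes a concerted suprafacial [3,3] shift through a chair with the E-alkene substituent equatorial; the allylic C–O bond breaks and the C2–C3 (C8–C8') bond of silyl ester 14 forms, and aqueous acid hydrolyses 14 to 15. No ring is closed. Both new stereocentres arise in this one event: C2 is fixed by the enolate geometry and C3 by the E alkene, and their pairing in the chair gives the anti (2R*,3R*) relationship, which becomes meso once carboxyl and vinyl are both methyl. The selectivity needed is E(O) enolisation plus chair topology; the first is secured by the absence of any polar cosolvent and the unbranched α-CH2, the second by the unhindered acyclic E-allyl unit, for which a boat has no advantage. The ester α-protons are far more acidic than the benzylic–allylic CH2 of the butenyl arm, so deprotonation at −78 °C should be regioselective, and the benzyl ethers, aryl ethers and alkene are inert to the base.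

Step 8
Reactants: 15 (2R*,3R*)-2,3-bis[4-(benzyloxy)-3,5-dimethoxybenzyl]pent-4-enoic acid
Product: 16 (2R*,3R*)-2,3-bis[4-(benzyloxy)-3,5-dimethoxybenzyl]pent-4-en-1-ol
Conditions: LiAlH4, THF, 0 °C → rt
Reagents that add atoms: none
Why: Hydride reduction of a carboxylic acid to the primary alcohol; the carboxylate/aluminate stage cannot enolise, so C2 keeps its configuration, and the isolated terminal alkene and the ethers are not reduced.

Step 9
Reactants: 16 (2R*,3R*)-2,3-bis[4-(benzyloxy)-3,5-dimethoxybenzyl]pent-4-en-1-ol
Product: 18 meso-(2R,3S)-2,3-bis[4-(benzyloxy)-3,5-dimethoxybenzyl]butane-1,4-diol, via cis-lactol 17 (not isolated)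
Conditions: OsO4 (2 mol %), NaIO4 (4 equiv), 2,6-lutidine, dioxane/H2O 3:1, rt; then NaBH4, MeOH, 0 °C
Reagents that add atoms: osmium tetroxide O=[Os](=O)(=O)=O (source of the new oxygen atom, catalytic); sodium periodate [Na+].[O-]I(=O)(=O)=O (stoichiometric oxidant that restores the osmium oxo ligands)
Why: Lemieux–Johnson cleavage of the terminal alkene followed by borohydride reduction. The new aldehyde is captured by the 4-hydroxyl as the five-membered lactol 17, which keeps the enolisable open form scarce under lutidine buffering, so the adjacent stereocentre should survive until NaBH4 reduces it to the symmetrical diol. The benzyl-protected arenes are not attacked by periodate.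

Step 10
Reactants: 18 meso-(2R,3S)-2,3-bis[4-(benzyloxy)-3,5-dimethoxybenzyl]butane-1,4-diol
Product: 19 meso-(2R,3S)-2,3-bis[4-(benzyloxy)-3,5-dimethoxybenzyl]butane-1,4-diyl dimethanesulfonate
Conditions: MsCl (2.5 equiv), Et3N, CH2Cl2, 0 °C
Reagents that add atoms: methanesulfonyl chloride CS(=O)(=O)Cl
Why: Sulfonylation of two primary alcohols under amine base; run cold with excess reagent so that the second hydroxyl is sulfonylated before a mono-mesylate can cyclise to a tetrahydrofuran.

Step 11
Reactants: 19 meso-(2R,3S)-2,3-bis[4-(benzyloxy)-3,5-dimethoxybenzyl]butane-1,4-diyl dimethanesulfonate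
Product: 20 meso-(2R,3S)-1,4-bis[4-(benzyloxy)-3,5-dimethoxyphenyl]-2,3-dimethylbutane
Conditions: LiBHEt3 (5 equiv), THF, 0 °C → rt
Reagents that add atoms: none
Why: SN2 displacement of primary sulfonates by the strongly nucleophilic triethylborohydride; substitution occurs only at the CH2 carbons, so both stereocentres are untouched and the meso relationship is carried through.

Step 12
Reactants: 20 meso-(2R,3S)-1,4-bis[4-(benzyloxy)-3,5-dimethoxyphenyl]-2,3-dimethylbutane
Product: 21 meso-(2R,3S)-1,4-bis(4-hydroxy-3,5-dimethoxyphenyl)-2,3-dimethylbutane (CNP0314108.1)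
Conditions: H2 (1 atm), 10% Pd/C, EtOAc/MeOH, rt
Reagents that add atoms: none
Why: Hydrogenolysis of aryl benzyl ethers over palladium on carbon; the chain has no alkene, halide or benzylic heteroatom left, so nothing else is reducible and the stereocentres are not involved.

## Compound list

1 | 4-allyl-2,6-dimethoxyphenol | C=CCc1cc(OC)c(O)c(OC)c1 | starting material
2 | benzyl bromide | BrCc1ccccc1 | starting material
3 | 5-allyl-2-(benzyloxy)-1,3-dimethoxybenzene | C=CCc1cc(OC)c(OCc2ccccc2)c(OC)c1 | intermediate
4 | methyl acrylate | C=CC(=O)OC | starting material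
5 | methyl (2E)-4-[4-(benzyloxy)-3,5-dimethoxyphenyl]but-2-enoate | COC(=O)/C=C/Cc1cc(OC)c(OCc2ccccc2)c(OC)c1 | intermediate
6 | (2E)-4-[4-(benzyloxy)-3,5-dimethoxyphenyl]but-2-en-1-ol | OC/C=C/Cc1cc(OC)c(OCc2ccccc2)c(OC)c1 | intermediate
7 | sinapic acid, (2E)-3-(4-hydroxy-3,5-dimethoxyphenyl)prop-2-enoic acid | COc1cc(/C=C/C(=O)O)cc(OC)c1O | starting material
8 | 3-(4-hydroxy-3,5-dimethoxyphenyl)propanoic acid | COc1cc(CCC(=O)O)cc(OC)c1O | intermediate
9 | benzyl 3-[4-(benzyloxy)-3,5-dimethoxyphenyl]propanoate | COc1cc(CCC(=O)OCc2ccccc2)cc(OC)c1OCc1ccccc1 | intermediate (not isolated)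
10 | 3-[4-(benzyloxy)-3,5-dimethoxyphenyl]propanoic acid | COc1cc(CCC(=O)O)cc(OC)c1OCc1ccccc1 | intermediate
11 | (2E)-4-[4-(benzyloxy)-3,5-dimethoxyphenyl]but-2-en-1-yl 3-[4-(benzyloxy)-3,5-dimethoxyphenyl]propanoate | COc1cc(CCC(=O)OC/C=C/Cc2cc(OC)c(OCc3ccccc3)c(OC)c2)cc(OC)c1OCc1ccccc1 | intermediate
12 | lithium E(O)-enolate of 11 (arylmethyl cis to the allyloxy oxygen, trans to OLi) | COc1cc(C/C=C(/O[Li])OC/C=C/Cc2cc(OC)c(OCc3ccccc3)c(OC)c2)cc(OC)c1OCc1ccccc1 | intermediate (not isolated)
13 | trimethylsilyl ketene acetal of 11 (arylmethyl cis to the allyloxy oxygen, trans to OSiMe3) | COc1cc(C/C=C(/O[Si](C)(C)C)OC/C=C/Cc2cc(OC)c(OCc3ccccc3)c(OC)c2)cc(OC)c1OCc1ccccc1 | intermediate (not isolated)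
14 | trimethylsilyl (2R*,3R*)-2,3-bis[4-(benzyloxy)-3,5-dimethoxybenzyl]pent-4-enoate (racemic) | COc1cc(C[C@@H](C(=O)O[Si](C)(C)C)[C@@H](C=C)Cc2cc(OC)c(OCc3ccccc3)c(OC)c2)cc(OC)c1OCc1ccccc1 | intermediate (not isolated)
15 | (2R*,3R*)-2,3-bis[4-(benzyloxy)-3,5-dimethoxybenzyl]pent-4-enoic acid (anti, racemic; one enantiomer drawn) | COc1cc(C[C@@H](C(=O)O)[C@@H](C=C)Cc2cc(OC)c(OCc3ccccc3)c(OC)c2)cc(OC)c1OCc1ccccc1 | intermediate
16 | (2R*,3R*)-2,3-bis[4-(benzyloxy)-3,5-dimethoxybenzyl]pent-4-en-1-ol (racemic) | COc1cc(C[C@@H](CO)[C@@H](C=C)Cc2cc(OC)c(OCc3ccccc3)c(OC)c2)cc(OC)c1OCc1ccccc1 | intermediate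
17 | 3,4-cis-3,4-bis[4-(benzyloxy)-3,5-dimethoxybenzyl]tetrahydrofuran-2-ol (racemic, mixture of anomers) | COc1cc(C[C@@H](CO4)[C@@H](C4O)Cc2cc(OC)c(OCc3ccccc3)c(OC)c2)cc(OC)c1OCc1ccccc1 | intermediate (not isolated)
18 | meso-(2R,3S)-2,3-bis[4-(benzyloxy)-3,5-dimethoxybenzyl]butane-1,4-diol | COc1cc(C[C@@H](CO)[C@@H](CO)Cc2cc(OC)c(OCc3ccccc3)c(OC)c2)cc(OC)c1OCc1ccccc1 | intermediate
19 | meso-(2R,3S)-2,3-bis[4-(benzyloxy)-3,5-dimethoxybenzyl]butane-1,4-diyl dimethanesulfonate | COc1cc(C[C@@H](COS(C)(=O)=O)[C@@H](COS(C)(=O)=O)Cc2cc(OC)c(OCc3ccccc3)c(OC)c2)cc(OC)c1OCc1ccccc1 | intermediate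
20 | meso-(2R,3S)-1,4-bis[4-(benzyloxy)-3,5-dimethoxyphenyl]-2,3-dimethylbutane | COc1cc(C[C@@H](C)[C@@H](C)Cc2cc(OC)c(OCc3ccccc3)c(OC)c2)cc(OC)c1OCc1ccccc1 | intermediate
21 | meso-(2R,3S)-1,4-bis(4-hydroxy-3,5-dimethoxyphenyl)-2,3-dimethylbutane (CNP0314108.1) | COc1cc(C[C@@H](C)[C@@H](C)Cc2cc(OC)c(O)c(OC)c2)cc(OC)c1O | target

## Step count and risk

Total step count: 12. Longest linear sequence: 10 steps (1, 2, 3, 6, 7, 8, 9, 10, 11, 12, from compound 1). The acid branch (steps 4 and 5) joins at step 6.

**Step 7 (key step).**
- What may go wrong: incomplete control of enolate geometry. Leakage to the Z(O) enolate lowers the anti/syn ratio of the rearrangement, and after step 11 this would appear as the racemic diastereomer. A smaller risk is deprotonation at the benzylic–allylic CH2 of the butenyl arm, with 1,4-elimination of the carboxylate. The ratio should be checked at 15 and again at the symmetrical diol 18, the more promising stage for purification by crystallisation.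
- Fallback: an Eschenmoser–Claisen variant that sets out from 10 and 6 and comes back at 16. Acid 10 is coupled with dimethylamine (EDC·HCl) to give 3-[4-(benzyloxy)-3,5-dimethoxyphenyl]-N,N-dimethylpropanamide F1. O-Methylation with Me3OBF4 gives N-{3-[4-(benzyloxy)-3,5-dimethoxyphenyl]-1-methoxypropylidene}-N-methylmethanaminium tetrafluoroborate F2. NaOMe in MeOH converts this into the amide acetal 3-[4-(benzyloxy)-3,5-dimethoxyphenyl]-1,1-dimethoxy-N,N-dimethylpropan-1-amine F3. Heating F3 with 6 in xylene at about 140 °C, with removal of methanol, exchanges one methoxy group and eliminates methanol. This gives the ketene N,O-acetal (1Z)-3-[4-(benzyloxy)-3,5-dimethoxyphenyl]-1-({(2E)-4-[4-(benzyloxy)-3,5-dimethoxyphenyl]but-2-en-1-yl}oxy)-N,N-dimethylprop-1-en-1-amine F4. In F4, allylic 1,3-strain against the NMe2 group places the arylmethyl group cis to the allyloxy oxygen. This is the same geometry as in 13, but it is set by strain instead of by kinetic deprotonation. The chair [3,3] shift then gives (2R*,3R*)-2,3-bis[4-(benzyloxy)-3,5-dimethoxybenzyl]-N,N-dimethylpent-4-enamide F5, and reduction with LiH2NBH3 in THF gives alcohol 16.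

**Step 2.**
- What may go wrong: migration of the allyl double bond into conjugation with the arene by ruthenium hydride species before metathesis, which leads to a chain one carbon short, and self-metathesis of 3.
- Fallback: a carbonyl olefination that sets out from 3 and comes back at 5. Oxidative cleavage of 3 (OsO4 cat., NaIO4, 2,6-lutidine, dioxane/H2O) gives [4-(benzyloxy)-3,5-dimethoxyphenyl]acetaldehyde F6. This is used at once in a Wittig reaction with Ph3P=CHCO2Me in CH2Cl2 at 0 °C, and the stabilised ylide should give the E enoate 5.

**Step 9.**
- What may go wrong: epimerisation at the carbon next to the aldehyde through the small open-chain population, which would move the cis-lactol into the trans series, and over-oxidation of the hemiacetal during the one-flask cleavage.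
- Fallback: a stepwise glycol route that sets out from 16 and comes back at 18 (through 17). Upjohn dihydroxylation (OsO4 cat., N-methylmorpholine N-oxide, acetone/H2O) gives 3,4-bis[4-(benzyloxy)-3,5-dimethoxybenzyl]pentane-1,2,5-triol F7 (3,4-configuration as in 16, epimers at C2), which is isolated and purified. The glycol is then cleaved with silica-supported NaIO4 in CH2Cl2 at 0 °C, and the mixture is filtered straight into NaBH4/MeOH. The aldehyde oxidation level then exists only briefly, under neutral, non-aqueous conditions and without osmium.

**Step 11.**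
- What may go wrong: attack of hydride at sulfur instead of carbon (S–O cleavage), which releases an alkoxide that displaces the neighbouring mesylate and closes a tetrahydrofuran.
- Fallback: a radical reduction that sets out from 19 and comes back at 20. Finkelstein exchange (NaI, acetone, reflux) gives meso-(2R,3S)-1,4-diiodo-2,3-bis[4-(benzyloxy)-3,5-dimethoxybenzyl]butane F8. Chain reduction with Bu3SnH and AIBN in toluene at 80 °C replaces both iodines by hydrogen without any oxygen nucleophile in the molecule.

## Further compounds

F1 | step 7 | 3-[4-(benzyloxy)-3,5-dimethoxyphenyl]-N,N-dimethylpropanamide | COc1cc(CCC(=O)N(C)C)cc(OC)c1OCc1ccccc1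
F2 | step 7 | N-{3-[4-(benzyloxy)-3,5-dimethoxyphenyl]-1-methoxypropylidene}-N-methylmethanaminium tetrafluoroborate | COc1cc(CCC(OC)=[N+](C)C)cc(OC)c1OCc1ccccc1.F[B-](F)(F)F
F3 | step 7 | 3-[4-(benzyloxy)-3,5-dimethoxyphenyl]-1,1-dimethoxy-N,N-dimethylpropan-1-amine | COc1cc(CCC(OC)(OC)N(C)C)cc(OC)c1OCc1ccccc1
F4 | step 7 | (1Z)-3-[4-(benzyloxy)-3,5-dimethoxyphenyl]-1-({(2E)-4-[4-(benzyloxy)-3,5-dimethoxyphenyl]but-2-en-1-yl}oxy)-N,N-dimethylprop-1-en-1-amine | COc1cc(C/C=C(/N(C)C)OC/C=C/Cc2cc(OC)c(OCc3ccccc3)c(OC)c2)cc(OC)c1OCc1ccccc1
F5 | step 7 | (2R*,3R*)-2,3-bis[4-(benzyloxy)-3,5-dimethoxybenzyl]-N,N-dimethylpent-4-enamide (racemic) | COc1cc(C[C@@H](C(=O)N(C)C)[C@@H](C=C)Cc2cc(OC)c(OCc3ccccc3)c(OC)c2)cc(OC)c1OCc1ccccc1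
F6 | step 2 | [4-(benzyloxy)-3,5-dimethoxyphenyl]acetaldehyde | O=CCc1cc(OC)c(OCc2ccccc2)c(OC)c1
F7 | step 9 | 3,4-bis[4-(benzyloxy)-3,5-dimethoxybenzyl]pentane-1,2,5-triol (3,4-configuration as in 16, epimers at C2) | COc1cc(C[C@@H](CO)[C@@H](C(O)CO)Cc2cc(OC)c(OCc3ccccc3)c(OC)c2)cc(OC)c1OCc1ccccc1
F8 | step 11 | meso-(2R,3S)-1,4-diiodo-2,3-bis[4-(benzyloxy)-3,5-dimethoxybenzyl]butane | COc1cc(C[C@@H](CI)[C@@H](CI)Cc2cc(OC)c(OCc3ccccc3)c(OC)c2)cc(OC)c1OCc1ccccc1
A1 | alternative 1 | (E)-2-(benzyloxy)-1,3-dimethoxy-5-(prop-1-en-1-yl)benzene | C/C=C/c1cc(OC)c(OCc2ccccc2)c(OC)c1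
A2 | alternative 1 | r-1,c-2-bis[4-(benzyloxy)-3,5-dimethoxyphenyl]-t-3,t-4-dimethylcyclobutane | C[C@@H]1[C@H](C)[C@@H](c2cc(OC)c(OCc3ccccc3)c(OC)c2)[C@H]1c1cc(OC)c(OCc2ccccc2)c(OC)c1
A3 | alternative 2 | 2,5-bis[4-(benzyloxy)-3,5-dimethoxyphenyl]-3,4-dimethylfuran | Cc1c(C)c(-c2cc(OC)c(OCc3ccccc3)c(OC)c2)oc1-c1cc(OC)c(OCc2ccccc2)c(OC)c1
A4 | alternative 2 | all-cis-2,5-bis(4-hydroxy-3,5-dimethoxyphenyl)-3,4-dimethyltetrahydrofuran | C[C@@H]1[C@H](C)[C@H](c2cc(OC)c(O)c(OC)c2)O[C@@H]1c1cc(OC)c(O)c(OC)c1
A5 | alternative 3 | meso-1,4-diiodo-2,3-dimethylbutane | IC[C@@H](C)[C@@H](C)CI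
A6 | alternative 3 | meso-1,4-bis(iodozincio)-2,3-dimethylbutane | I[Zn]C[C@@H](C)[C@@H](C)C[Zn]I
A7 | alternative 3 | 2-(benzyloxy)-5-bromo-1,3-dimethoxybenzene | COc1cc(Br)cc(OC)c1OCc1ccccc1
A8 | alternative 3 | meso-1,4-bis[4-(benzyloxy)-3,5-dimethoxyphenyl]-2,3-dimethylbutane (identical with 20) | COc1cc(C[C@@H](C)[C@@H](C)Cc2cc(OC)c(OCc3ccccc3)c(OC)c2)cc(OC)c1OCc1ccccc1
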